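## Retrosynthetic overview

- The target is the C8–C8' dimer of 5,6,7,4'-tetrahydroxyisoflavone. Eight aryl ether cleavages come last. Before them, both rings C are opened at O1–C2/C2–C3 (one carbon from a formamide acetal) and at C4–C4a (acylation with 4-methoxyphenylacetic acid, which also brings rings B).
- The plan rests on one feature of each fully substituted ring A. The oxygens on C6 and C8a are para to each other, and the axis carbon C8 lies between the oxygen-bearing C7 and C8a. This is the pattern of a 4-alkoxyphenol assembled from a carbene carbon (C8a), an alkyne (C8, C7), CO (C6) and a vinyl unit (C5, C4a).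
- Both rings A are therefore cut at C8a–C8, C7–C6 and C6–C5. This leads to two alkenyl(benzyloxy)carbene chromium complexes and 1,4-bis(trimethylsilyl)buta-1,3-diyne, whose central sp–sp bond is kept as the biaryl axis.
- SiMe3 on C7 stands in for oxygen, and benzyl marks C8a–O for the pyranone closure. The ipso-iodination is placed before O-methylation of C6–OH, because in the methyl ether C4a–H (ortho to both C5–OEt and C8a–OBn) would compete with C7–Si.
- Ring order: A and A' together in the key step, then C and C' together. Rings B arrive preformed.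

Key step: step 3

Assumption: the SMILES gives no descriptor for the C8–C8' axis, so the racemic atropisomer is taken as the target.

## Route

Step 1
Reactants: 1 (Z)-1-bromo-2-ethoxyethene; 2 chromium hexacarbonyl Cr(CO)6
Product: 5 tetramethylammonium pentacarbonyl[(Z)-3-ethoxy-1-oxidoprop-2-en-1-ylidene]chromate, via (Z)-2-ethoxyvinyllithium 3 (not isolated), via lithium acylchromate 4 (not isolated)
Conditions: n-BuLi, Et2O, −78 °C; cannulate into Cr(CO)6, THF, −78 → 0 °C; evaporate; Me4NBr, degassed H2O, 0 °C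
Reagents that add atoms: tetramethylammonium bromide, C[N+](C)(C)C.[Br-]
Why: Bromine–lithium exchange keeps the Z geometry because the ethoxy oxygen chelates lithium, the vinyllithium adds to a carbonyl ligand of Cr(CO)6 as in the first stage of the Fischer carbene synthesis, and salt metathesis gives an acylchromate that can be dried and stored.

Step 2
Reactants: 5 tetramethylammonium acylchromate; 6 benzyl alcohol
Product: 8 pentacarbonyl[(Z)-1-(benzyloxy)-3-ethoxyprop-2-en-1-ylidene]chromium, via acetoxycarbene complex 7 (not isolated)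
Conditions: AcBr, CH2Cl2, −40 °C; BnOH (1.1 equiv), −40 → 0 °C
Reagents that add atoms: none
Why: O-Acylation gives a strongly electrophilic acyloxycarbene that undergoes addition–elimination with benzyl alcohol at the carbene carbon (the alkoxy-exchange route to Fischer carbenes), and at −40 °C this should be much faster than exchange at the vinylogous ethoxy-bearing carbon.

Step 3
Reactants: 8 benzyloxycarbene complex (2.5 equiv); 9 1,4-bis(trimethylsilyl)buta-1,3-diyne
Product: 12 2,2'-bis(benzyloxy)-4,4'-diethoxy-6,6'-bis(trimethylsilyl)biphenyl-5,5'-diol, via alkynylphenol 10 (not isolated), via bis(tricarbonylchromium) complex 11 (not isolated)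
Conditions: THF (0.3 M in 9), 55 °C then 70 °C, Ar, sealed flask; then Et2O, air, rt
Reagents that add atoms: none
Why: Proposed new method: thermal loss of one CO from 8 (zerovalent chromium; the Z-ethoxy oxygen can hold the vacated site as a hemilabile donor) lets one alkyne of 9 insert into the Cr=C bond (C8a–C8), and migration of a CO ligand onto the new chromium-bound carbon (C7–C6) gives a silyl-substituted dienylketene. Ring A closes by 6π electrocyclisation of this ketene onto the ethoxy-bearing vinyl carbon (C6–C5) followed by enolisation to alkynylphenol 10, and ring A' closes in the same mode after a second molecule of 8 has engaged the remaining aryl(silyl)alkyne, which leaves the former sp–sp bond as the C8–C8' axis. The closest known reaction type is the Dötz benzannulation of alkenyl(alkoxy)carbene chromium complexes with silylalkynes to o-silylphenols; what has not been shown is its twofold use on a bis-silylated conjugated diyne with a β-alkoxyvinyl carbene to give a tetra-ortho-substituted biaryl. The step needs regioselectivity in both insertions, with the silicon-bearing alkyne carbon ending next to the CO-derived C6: the tetrahedral SiMe3 group is clearly larger than the rod-shaped alkynyl group in the first event, whereas in the second it competes with a twisted 2,6-disubstituted aryl group and is helped only by the tendency of silicon to sit on the chromium-bound carbon. It also needs CO insertion to beat five-membered-ring formation, which the donor ethoxy group could favour, and chromium, THF, moderate temperature and high concentration are the known levers in favour of the phenol. No stereocentre is created, the alkene geometry of 8 (which may equilibrate through its push–pull character) is erased on aromatisation, and the axis forms as a racemate.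

Step 4
Reactants: 12 bis(o-silylphenol)
Product: 13 2,2'-bis(benzyloxy)-4,4'-diethoxy-6,6'-diiodobiphenyl-5,5'-diol
Conditions: NIS (2.1 equiv), anhydrous MeCN–CH2Cl2, −20 → 0 °C, dark; aq Na2S2O3
Reagents that add atoms: N-iodosuccinimide, O=C1CCC(=O)N1I
Why: This is an ipso-iododesilylation (electrophilic aromatic substitution at the silicon-bearing carbon), and with C6–OH still free C7 is ortho to the strongest donor of the ring and carries the cation-stabilising silicon, so it should outrun C4a–H, which is why iodination precedes methylation.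

Step 5
Reactants: 13 diiodobiphenyldiol
Product: 14 2,2'-bis(benzyloxy)-4,4'-diethoxy-6,6'-diiodo-5,5'-dimethoxybiphenyl
Conditions: MeI, K2CO3, DMF, rt → 40 °C
Reagents that add atoms: iodomethane, CI
Why: This is a Williamson ether synthesis in which the flanking ethoxy and iodo groups slow but should not stop attack of the phenoxide on the small electrophile, and no other acidic site is present.

Step 6
Reactants: 14 diiodide
Product: 15 2,2'-bis(benzyloxy)-4,4'-diethoxy-5,5',6,6'-tetramethoxybiphenyl
Conditions: NaOMe, CuI (30 mol % per iodide), DMF–MeOH, 110 °C, sealed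
Reagents that add atoms: sodium methoxide, C[O-].[Na+]
Why: This is an Ullmann-type copper-catalysed C–O coupling of an aryl iodide with methoxide, a standard entry to polymethoxyarenes in which the ortho methoxy group assists copper, and the benzyl, ethyl and methyl ethers are inert to methoxide.

Step 7
Reactants: 15 bis(benzyl ether)
Product: 16 4,4'-diethoxy-5,5',6,6'-tetramethoxybiphenyl-2,2'-diol
Conditions: H2 (1 atm), Pd/C, EtOAc–MeOH, rt
Reagents that add atoms: none
Why: Catalytic hydrogenolysis cleaves only the benzylic C–O bonds, so the C8a oxygens are freed selectively while C5, C6 and C7 stay alkylated.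

Step 8
Reactants: 16 biphenyl-2,2'-diol; 17 4-methoxyphenylacetic acid (2.5 equiv)
Product: 18 3,3'-bis[(4-methoxyphenyl)acetyl]-4,4'-diethoxy-5,5',6,6'-tetramethoxybiphenyl-2,2'-diol
Conditions: BF3·OEt2 (solvent and promoter), 85 °C; aq NaOAc
Reagents that add atoms: none
Why: This is a Friedel–Crafts acylation of a phenol in BF3·OEt2, which runs through O-acylation and Fries shift and is the standard deoxybenzoin entry to isoflavones, and C4a is the only unsubstituted carbon of each ring A and is ortho to the free C8a–OH.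

Step 9
Reactants: 18 bis(deoxybenzoin)
Product: 20 5,5'-diethoxy-6,6',7,7'-tetramethoxy-3,3'-bis(4-methoxyphenyl)-4H,4'H-[8,8'-bichromene]-4,4'-dione, via bis(enaminone) 19 (not isolated)
Conditions: Me2NCH(OMe)2, toluene, 95 °C; AcOH, 60 °C
Reagents that add atoms: N,N-dimethylformamide dimethyl acetal, COC(OC)N(C)C
Why: Condensation of the acidic benzylic CH2 with the formamide acetal gives the enaminone, and addition of C8a–OH with loss of dimethylamine closes each ring C (the established one-carbon annulation of 2-hydroxydeoxybenzoins), while closure toward C5 is excluded because C5–O is still ethylated.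

Step 10
Reactants: 20 octa-ether
Product: 21 5,5',6,6',7,7'-hexahydroxy-3,3'-bis(4-hydroxyphenyl)-4H,4'H-[8,8'-bichromene]-4,4'-dione (target, racemic axis)
Conditions: BBr3 (24 equiv), CH2Cl2, −78 °C → rt, Ar; ice–water, work-up under Ar
Reagents that add atoms: none
Why: Lewis-acid cleavage of aryl methyl and ethyl ethers with BBr3 is standard for polyalkoxyisoflavones, is chelation-assisted at C5, and at or below room temperature should avoid the Wessely–Moser ring opening and reclosure that hot mineral acid could cause and that would move the axis from C8 to C6.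

## Compound list

1 | (Z)-1-bromo-2-ethoxyethene | CCO/C=C\Br | starting material
2 | chromium hexacarbonyl, Cr(CO)6 | O=C=[Cr](=C=O)(=C=O)(=C=O)(=C=O)=C=O | starting material
3 | (Z)-2-ethoxyvinyllithium | CCO/C=C\[Li] | intermediate
4 | lithium pentacarbonyl[(Z)-3-ethoxy-1-oxidoprop-2-en-1-ylidene]chromate | CCO/C=C\C([O-])=[Cr](=C=O)(=C=O)(=C=O)(=C=O)=C=O.[Li+] | intermediate
5 | tetramethylammonium pentacarbonyl[(Z)-3-ethoxy-1-oxidoprop-2-en-1-ylidene]chromate | CCO/C=C\C([O-])=[Cr](=C=O)(=C=O)(=C=O)(=C=O)=C=O.C[N+](C)(C)C | intermediate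
6 | benzyl alcohol | OCc1ccccc1 | starting material
7 | pentacarbonyl[(Z)-1-(acetyloxy)-3-ethoxyprop-2-en-1-ylidene]chromium | CCO/C=C\C(OC(C)=O)=[Cr](=C=O)(=C=O)(=C=O)(=C=O)=C=O | intermediate
8 | pentacarbonyl[(Z)-1-(benzyloxy)-3-ethoxyprop-2-en-1-ylidene]chromium | CCO/C=C\C(OCc1ccccc1)=[Cr](=C=O)(=C=O)(=C=O)(=C=O)=C=O | intermediate
9 | 1,4-bis(trimethylsilyl)buta-1,3-diyne | C[Si](C)(C)C#CC#C[Si](C)(C)C | starting material
10 | 4-(benzyloxy)-6-ethoxy-2-(trimethylsilyl)-3-[(trimethylsilyl)ethynyl]phenol | CCOc1cc(OCc2ccccc2)c(C#C[Si](C)(C)C)c([Si](C)(C)C)c1O | intermediate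
11 | bis(tricarbonylchromium) complex of 12, one Cr(CO)3 on each new ring (hapticity not expressible, written as components) | CCOc1cc(OCc2ccccc2)c(-c2c(OCc3ccccc3)cc(OCC)c(O)c2[Si](C)(C)C)c([Si](C)(C)C)c1O.O=C=[Cr](=C=O)=C=O.O=C=[Cr](=C=O)=C=O | intermediate
12 | 2,2'-bis(benzyloxy)-4,4'-diethoxy-6,6'-bis(trimethylsilyl)biphenyl-5,5'-diol (biphenyl C1 = C8, C2 = C8a, C3 = C4a, C4 = C5, C5 = C6, C6 = C7) | CCOc1cc(OCc2ccccc2)c(-c2c(OCc3ccccc3)cc(OCC)c(O)c2[Si](C)(C)C)c([Si](C)(C)C)c1O | intermediate
13 | 2,2'-bis(benzyloxy)-4,4'-diethoxy-6,6'-diiodobiphenyl-5,5'-diol | CCOc1cc(OCc2ccccc2)c(-c2c(OCc3ccccc3)cc(OCC)c(O)c2I)c(I)c1O | intermediate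
14 | 2,2'-bis(benzyloxy)-4,4'-diethoxy-6,6'-diiodo-5,5'-dimethoxybiphenyl | CCOc1cc(OCc2ccccc2)c(-c2c(OCc3ccccc3)cc(OCC)c(OC)c2I)c(I)c1OC | intermediate
15 | 2,2'-bis(benzyloxy)-4,4'-diethoxy-5,5',6,6'-tetramethoxybiphenyl | CCOc1cc(OCc2ccccc2)c(-c2c(OCc3ccccc3)cc(OCC)c(OC)c2OC)c(OC)c1OC | intermediate
16 | 4,4'-diethoxy-5,5',6,6'-tetramethoxybiphenyl-2,2'-diol | CCOc1cc(O)c(-c2c(O)cc(OCC)c(OC)c2OC)c(OC)c1OC | intermediate
17 | 4-methoxyphenylacetic acid | COc1ccc(CC(=O)O)cc1 | starting material
18 | 3,3'-bis[(4-methoxyphenyl)acetyl]-4,4'-diethoxy-5,5',6,6'-tetramethoxybiphenyl-2,2'-diol | CCOc1c(C(=O)Cc2ccc(OC)cc2)c(O)c(-c2c(O)c(C(=O)Cc3ccc(OC)cc3)c(OCC)c(OC)c2OC)c(OC)c1OC | intermediate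
19 | 3,3'-bis[3-(dimethylamino)-2-(4-methoxyphenyl)prop-2-enoyl]-4,4'-diethoxy-5,5',6,6'-tetramethoxybiphenyl-2,2'-diol (push–pull alkene, geometry not fixed) | CCOc1c(C(=O)C(=CN(C)C)c2ccc(OC)cc2)c(O)c(-c2c(O)c(C(=O)C(=CN(C)C)c3ccc(OC)cc3)c(OCC)c(OC)c2OC)c(OC)c1OC | intermediate
20 | 5,5'-diethoxy-6,6',7,7'-tetramethoxy-3,3'-bis(4-methoxyphenyl)-4H,4'H-[8,8'-bichromene]-4,4'-dione | O=c1c(-c2ccc(OC)cc2)coc2c(-c3c(OC)c(OC)c(OCC)c4c(=O)c(-c5ccc(OC)cc5)coc34)c(OC)c(OC)c(OCC)c12 | intermediate
21 | 5,5',6,6',7,7'-hexahydroxy-3,3'-bis(4-hydroxyphenyl)-4H,4'H-[8,8'-bichromene]-4,4'-dione (CNP0254964.0) | O=c1c(-c2ccc(O)cc2)coc2c(-c3c(O)c(O)c(O)c4c(=O)c(-c5ccc(O)cc5)coc34)c(O)c(O)c(O)c12 | target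

## Step count and risks

Total step count: 10. Longest linear sequence: 10 steps (1 → 21).

### Step 3 (double benzannulation)

- The sequence may stop after the first ring, because the second alkyne is shielded by a silyl group and a 2,6-disubstituted aryl group.
- The second insertion may run with reversed orientation.
- The donor ethoxy group may divert the vinylcarbene into five-membered-ring formation without CO uptake.
- The silyl-stabilised ketene may persist without cyclising.

The fallback gives up the diyne and makes the axis by aryl–aryl coupling with known chemistry. It sets out from 17 and returns at 21.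

- 17 would be condensed with commercial 3,4,5-trimethoxyphenol in BF3·OEt2 at 85 °C to 1-(2-hydroxy-4,5,6-trimethoxyphenyl)-2-(4-methoxyphenyl)ethanone F1.
- Closure with Me2NCH(OMe)2 would give 5,6,7-trimethoxy-3-(4-methoxyphenyl)chromen-4-one F2.
- Iodination at the only free ring A carbon (NIS, TFA, MeCN) would give 8-iodo-5,6,7-trimethoxy-3-(4-methoxyphenyl)chromen-4-one F3.
- A classical Ullmann homocoupling (activated copper bronze, DMF, 150 °C) would give 5,5',6,6',7,7'-hexamethoxy-3,3'-bis(4-methoxyphenyl)-8,8'-bichromene-4,4'-dione F4.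
- BBr3 as in step 10 would then give 21.

### Step 4 (ipso-iodination)

- The 4-benzyloxyphenol may be oxidised with loss of benzyl instead of being substituted.
- Iodination may spill over to C4a–H.

The fallback caps the phenol and blocks C4a with a traceless halogen. It sets out from 12 and returns at 16.

- Methylation (MeI, K2CO3, DMF) would give 2,2'-bis(benzyloxy)-4,4'-diethoxy-5,5'-dimethoxy-6,6'-bis(trimethylsilyl)biphenyl F5.
- NCS in DMF, which attacks activated C–H far more readily than C–Si, would give 2,2'-bis(benzyloxy)-3,3'-dichloro-4,4'-diethoxy-5,5'-dimethoxy-6,6'-bis(trimethylsilyl)biphenyl F6.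
- ICl in CH2Cl2 at 0 °C then has only the silicon-bearing carbon left to attack. It would give 2,2'-bis(benzyloxy)-3,3'-dichloro-4,4'-diethoxy-6,6'-diiodo-5,5'-dimethoxybiphenyl F7.
- NaOMe/CuI leaves the aryl chloride untouched and would give 2,2'-bis(benzyloxy)-3,3'-dichloro-4,4'-diethoxy-5,5',6,6'-tetramethoxybiphenyl F8.
- H2, Pd/C and Et3N would remove benzyl and chlorine together to give 16.

### Step 6 (double methoxylation)

- Reductive loss of iodine may outrun C–O bond formation at an iodide flanked by a methoxy group and the biaryl axis.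
- The exchange may stall after the first iodide.

The fallback replaces copper catalysis by a carbanion route. It sets out from 14 and returns at 15.

- t-BuLi (4.2 equiv, THF, −78 °C), B(OMe)3 and acidic work-up would give [2,2'-bis(benzyloxy)-4,4'-diethoxy-5,5'-dimethoxybiphenyl-6,6'-diyl]diboronic acid F9.
- H2O2/NaOH at 0 °C would give 2,2'-bis(benzyloxy)-4,4'-diethoxy-5,5'-dimethoxybiphenyl-6,6'-diol F10.
- MeI/K2CO3 in DMF would give 15.

## Further compounds

F1 | step 3 | 1-(2-hydroxy-4,5,6-trimethoxyphenyl)-2-(4-methoxyphenyl)ethanone | COc1ccc(CC(=O)c2c(O)cc(OC)c(OC)c2OC)cc1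
F2 | step 3 | 5,6,7-trimethoxy-3-(4-methoxyphenyl)chromen-4-one | COc1ccc(-c2coc3cc(OC)c(OC)c(OC)c3c2=O)cc1
F3 | step 3 | 8-iodo-5,6,7-trimethoxy-3-(4-methoxyphenyl)chromen-4-one | COc1ccc(-c2coc3c(I)c(OC)c(OC)c(OC)c3c2=O)cc1
F4 | step 3 | 5,5',6,6',7,7'-hexamethoxy-3,3'-bis(4-methoxyphenyl)-8,8'-bichromene-4,4'-dione | O=c1c(-c2ccc(OC)cc2)coc2c(-c3c(OC)c(OC)c(OC)c4c(=O)c(-c5ccc(OC)cc5)coc34)c(OC)c(OC)c(OC)c12
F5 | step 4 | 2,2'-bis(benzyloxy)-4,4'-diethoxy-5,5'-dimethoxy-6,6'-bis(trimethylsilyl)biphenyl | CCOc1cc(OCc2ccccc2)c(-c2c(OCc3ccccc3)cc(OCC)c(OC)c2[Si](C)(C)C)c([Si](C)(C)C)c1OC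
F6 | step 4 | 2,2'-bis(benzyloxy)-3,3'-dichloro-4,4'-diethoxy-5,5'-dimethoxy-6,6'-bis(trimethylsilyl)biphenyl | CCOc1c(Cl)c(OCc2ccccc2)c(-c2c(OCc3ccccc3)c(Cl)c(OCC)c(OC)c2[Si](C)(C)C)c([Si](C)(C)C)c1OC
F7 | step 4 | 2,2'-bis(benzyloxy)-3,3'-dichloro-4,4'-diethoxy-6,6'-diiodo-5,5'-dimethoxybiphenyl | CCOc1c(Cl)c(OCc2ccccc2)c(-c2c(OCc3ccccc3)c(Cl)c(OCC)c(OC)c2I)c(I)c1OC
F8 | step 4 | 2,2'-bis(benzyloxy)-3,3'-dichloro-4,4'-diethoxy-5,5',6,6'-tetramethoxybiphenyl | CCOc1c(Cl)c(OCc2ccccc2)c(-c2c(OCc3ccccc3)c(Cl)c(OCC)c(OC)c2OC)c(OC)c1OC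
F9 | step 6 | [2,2'-bis(benzyloxy)-4,4'-diethoxy-5,5'-dimethoxybiphenyl-6,6'-diyl]diboronic acid | CCOc1cc(OCc2ccccc2)c(-c2c(OCc3ccccc3)cc(OCC)c(OC)c2B(O)O)c(B(O)O)c1OC
F10 | step 6 | 2,2'-bis(benzyloxy)-4,4'-diethoxy-5,5'-dimethoxybiphenyl-6,6'-diol | CCOc1cc(OCc2ccccc2)c(-c2c(OCc3ccccc3)cc(OCC)c(OC)c2O)c(O)c1OC
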